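**Two charges.** Tuesday's small charge, c(starting material) = 0.40 M, and Monday's large one, 1.6 M, both ran under gas held at 200 mM, with no reagent dissolved at the start. Violet and teal are one recipe lying between those charges, read at two times.

| flask | starting material | gas | remark | time |
|---|---|---|---|---|
| Tuesday's | 0.40 M | 200 mM (held) | run made earlier |  |
| Monday's | 1.6 M | 200 mM (held) | run made earlier |  |
| violet | 0.80 M | 200 mM (held) |  | 25 min |
| teal | 0.80 M | 200 mM (held) |  | 50 min |

| run | time / min | isomer of the product / % | target / % | starting material / % |
|---|---|---|---|---|
| Tuesday's | 5.00 | 30 | 35 | 36 |
| Tuesday's | 10.0 | 51 | 34 | 14 |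
| Tuesday's | 15.0 | 63 | 30 | 10 |
| Tuesday's | 20.0 | 71 | 25 | 8 |
| Tuesday's | 25.0 | 78 | 18 | 5 |
| Tuesday's | 30.0 | 85 | 12 | 7 |
| Monday's | 2.00 | 6 | 7 | 85 |
| Monday's | 6.00 | 18 | 22 | 55 |
| Monday's | 10.0 | 34 | 29 | 37 |
| Monday's | 15.0 | 50 | 31 | 19 |
| Monday's | 25.0 | 71 | 23 | 7 |
| Monday's | 30.0 | 77 | 15 | 6 |

(each reading ± 1.5 percentage points)

- which of these there is most of at the end, counted by the starting material in it, violet (starting material / isomer of the product / target)
- which of these there is most of at the end, counted by the starting material in it, teal (starting material / isomer of the product / target)
- the largest of these amounts at the end, in percent of the starting material charged, violet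
- the largest of these amounts at the end, in percent of the starting material charged, teal

- at the start none of reagent is dissolved
- the analysis behind the earlier runs scatters by 1.5 percentage points, standard deviation
- what may be going on: starting material + reagent <-> target; starting material + reagent <-> isomer of the product; gas <-> reagent

**The remainder.** I call remainder whatever is not isomer of the product. If its late fall is pseudo-first-order, it halves in a fixed time, and two charges a factor 4.00 apart should give one time. Equal times are the zero of my scale.

**Two ways.** From 15.0 min to 30.0 min, Tuesday's remainder goes from 37.0% to 15.0%, which gives 11.5 min. Monday's goes from 50.0% to 23.0%, which gives 13.4 min. They part, and I suspect Tuesday's last row, whose readings sum to 104% of the charge. Counted instead as target plus starting material, Tuesday's remainder gives 14.0 min. So I distrust that isomer reading and carry Monday's figure as the halving time of the remainder.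

**My reckoning.** Violet's charge of 0.80 M stands a factor 2.00 above Tuesday's and a factor 2.00 below Monday's. So for violet at 25 min I take the mean of the two remainders at that time, 22.0% and 29.0%, which is 25.5%. That puts isomer at 74.5%. Teal runs 25.0 min longer, which is 1.87 halvings, so I reckon its remainder at 6.99% and its isomer at 93.0%. By this reckoning violet and teal each hold more isomer than remainder, so I expect isomer to be the largest in both, however the remainder is split.

**The forecast.** It names isomer of the product for violet at 75% and isomer of the product for teal at 90%, on this ground: “Target is the kinetic product and then drains to isomer through reversal”. Its teal figure stands 3 percentage points under mine.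

**The flask.** Violet gives isomer of the product at 75.9%, and teal gives isomer of the product at 92.8%, so the forecast is right on all its marks.

    starting material + reagent ⇌ target (K = 11.0 /M, k = 0.0327 /M/s)
    starting material + reagent ⇌ isomer of the product (K = 1000 /M, k = 0.0190 /M/s)
    gas ⇌ reagent, rate k3*(csat - [reagent]) (kL = 0.0124 /s)

**Reading later.** Violet's simulated remainder at 25 min is 24.1%. Carried forward by the halving time, that remainder becomes 6.60% for teal, where the flask holds 7.20%. The same reckoning on the neighbour, violet read at 1.5 h, gives 0.832%. That flask holds 2.19%, as target 1.55% and starting material 0.638%. At 250 min violet still holds 1.57% of the two.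

(The data are simulated with constants of no real substance; scatter was added.)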